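Find which flask holds the most target when the run ends.

| flask | substrate | reagent | temperature | time |
|---|---|---|---|---|
| Friday's | 0.020 M | 0.0190 M | 100 °C | 25 min |
| Monday's | 0.020 M | 0.0190 M | 60 °C | 25 min |
| Thursday's | 0.020 M | 0.0190 M | 80 °C | 25 min |

    substrate ⇌ other conformer (K1 = 2.8, k1 = 0.0028 /s, Ea1 = 94.0 kJ/mol, ΔH1 = −41.0 kJ/mol)
    substrate + reagent → target (k2 = 0.12 /M/s, Ea2 = 50.0 kJ/mol)
    reagent + other conformer → isomer of the product (k3 = 0.040 /M/s, Ea3 = 75.0 kJ/mol)
    substrate + target → side product (k4 = 0.049 /M/s, Ea4 = 83.0 kJ/mol)
    (constants at 100 °C)

- percent here means substrate units held: one side product counts as two
- at 100 °C the constants are as listed, elsewhere as the activation energies and enthalpies make them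
- in a conversion other conformer counts as not yet reacted

- the flask with the highest amount of target, in percent of the substrate charged ("all alike" if they lie within 1.5 percentage points) (Friday's / Monday's / Thursday's / all alike)
- final target, as a percentage of the substrate charged, in Friday's
- final target, as a percentage of the substrate charged, in Monday's
- final target, as a percentage of the substrate charged, in Thursday's

Compare two times. At the start the flask holds no other conformer and no target. So the isomer step, the side-product step and the return of other conformer each begin at zero, and substrate has two exits. For the reagent time, take one over the constant of the reaction with reagent times the reagent charged. For the conformer time, take one over the forward constant of the conformer change.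

Friday's gives a reagent time of 7.31 min and a conformer time of 5.95 min. Going down to Monday's temperature, the conformer change slows by a factor 38 and the reaction with reagent by a factor 6.9. So Monday's gives 50.6 min and 226 min.

Now divide the conformer time by the reagent time. Both exits draw on the same substrate, so substrate drops out. Time stays in through reagent, which falls during the run, so the quotient holds for reagent as charged. For Monday's the quotient is 4.47. Call it the split, a selectivity factor: target formed per other conformer formed at the start, forward step counted. Friday's split is 0.814, and it is the poorer one.

Hold both flasks against the clock. In Monday's the reagent time exceeds the run of 25 min, so that flask is clean but unfinished. In Friday's both times are shorter than the run, but the conformer exit is the quicker one. Thursday's stands between them in temperature, so its split and its reagent time lie between theirs. I commit to Thursday's. For Monday's yield, note that substrate and reagent are charged nearly alike. So let them fall together as a second-order pair and set the conformer exit aside. Target is then the run over the run plus the reagent time, an estimate of 33.1% of the substrate charged in Monday's.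

The forecast also names Thursday's, with 37% in Friday's, 30% in Monday's and 41% in Thursday's. Its ground is that “the yield peaks at the intermediate” temperature.

The run puts Thursday's on top with 41.9%, against 38.6% in Friday's and 30.6% in Monday's. Monday's split went from 4.47 at the start to 3.0 at 25.0 min, with reagent at 66.8% of its charge, and target there stands 3.70 times over other conformer. Charge Monday's flask with 0.048 M of reagent instead, and the split at the start becomes 11.3. That flask ends with 60.8% target against 5.85% other conformer, a ratio of 10.4.

The constants used here are made up; no experiment stands behind them.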